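## The problem

The target 30 is a (2S)-flavanone: a benzo ring A fused to a dihydropyranone ring C that carries a 4-hydroxy-3-methoxyphenyl ring B at C2. Ring A is a phloroglucinol nucleus with oxygen on C5, C7 and C8a, and C6, the carbon between O5 and O7, bears a 2-methylbut-3-en-2-yl (1,1-dimethylallyl) group, so a quaternary carbon sits on the most crowded arene position while C8 keeps its hydrogen. Electrophilic alkylation of a phloroglucinol would give the linear prenyl isomer or mixtures over C6 and C8, and a Claisen approach has to tell these two carbons apart. The three ring A oxygens must also be told apart, because closing ring C through O5 instead of O8a would give the 8-substituted isomer. C2 is the only stereocentre and nothing in the molecule can direct it, so it must be set by a catalyst; because a flavanone opens to the achiral chalcone by retro-oxa-Michael reaction under base, it is best set late and kept from base and fluoride afterwards. The terminal vinyl group excludes hydrogenolysis and strong acid (protonation leads to cyclisation onto a flanking phenol), the ring B methyl ether excludes a global Lewis-acid dealkylation, and the free phloroglucinol is easily oxidised. What makes the plan possible is the pattern of ring A itself: oxygen on C5, C7 and C8a, carbon on C6 and hydrogen on C8 is what a 3-alkoxy-4-alkylcyclobutenone and a siloxyalkyne assemble in a benzannulation, with each oxygen arriving in a different state (free hydroxyl on C5, alkyl ether on C7, silyl ether on C8a).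

## Retrosynthesis

**30 from 29.** No skeletal bond is cut; three methoxymethyl acetals are removed. Acetals are chosen because a flavanone tolerates dilute acid but not base or fluoride, and benzyl ethers are excluded by the vinyl group. The forward step asks only that methanolic acid at room temperature spares the monosubstituted alkene.

**29 from 24 and 28.** The C2–C1' bond is cut, so ring B arrives as boronic acid 28 in a rhodium-catalysed conjugate addition to the 2-unsubstituted chromone 24. The neighbouring cuts are weaker:
- O1–C2 (oxa-Michael closure of a hydroxychalcone) gives poor catalyst control without an extra activating group.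
- C2–H (conjugate reduction of the corresponding flavone) meets a less electrophilic 2-aryl vinylogous ester and is less well precedented.

Aryl addition to chromones is an established catalytic route to 2-arylchroman-4-ones and is the most convergent. 24 is achiral, and 28 is two steps from bromophenol 25 through 26. The forward step must give face selectivity from the ligand under conditions mild enough that the rhodium enolate does not open the pyranone.

**24 from 21 through 23.** The O1–C2 bond is cut: the ortho-silyloxyaryl ethynyl ketone 21 closes to a chromone when fluoride frees O8a. O5 is an acetal, so O8a is the only oxygen able to close. The same fluoride treatment, continued hot, removes the 2-(trimethylsilyl)ethyl group from O7 (through 22 to 23). That group is what the cyclobutenone synthesis can deliver, but its removal needs fluoride, so it is exchanged for an acetal (23 to 24) before any stereocentre exists. The alternative, an enaminone closure from an ortho-hydroxyacetophenone, would need a less selective C-acetylation of ring A.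

**21 from 17 through 18, 19 and 20.** C3–C4 is cut (addition of an ethynylmagnesium halide to aldehyde 19, then oxidation of carbinol 20), and C4–C4a is cut (ortho-formylation of phenol 17 to 18). In 17 the free hydroxyl on C5 has one ortho carbon blocked by the tertiary group, so a phenoxide-directed formylation can only reach C4a; electrophilic formylation without this direction would not distinguish C4a from C8. Capping O5 (18 to 19) completes the differentiation of the three oxygens.

**17 from 9 and 14 (key disconnection).** Three bonds of ring A are cut: C4a–C5, C8–C8a and C5–C6. Against attaching the tertiary allyl group to a preformed arene, this cut brings the quaternary carbon in from an aliphatic acid and fixes its position by the connectivity of the four-membered ring. The precursors contain no arene: cyclobutenone 9 supplies C5 to C8 with O7 as an alkyl ether, and siloxyalkyne 14 supplies C4a and C8a with O8a as a silyl ether. The forward reaction must show the correct polarity in the ketene–alkyne cycloaddition, leave the vinyl group alone, and tautomerise the cyclohexadienone faster than its allyl group can migrate.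

**9 from 7 and 5.** The two ring bonds made in a ketene–ynol ether [2+2] cycloaddition are cut; ketene 8 comes from acid chloride 7, itself from acid 6. Ynol ether 5 comes from alcohol 1 and chloroalkene 2 through 3 and 4. The 2-(trimethylsilyl)ethyl group is chosen because it survives strong base and heat and later leaves with fluoride.

**14 from 10.** The C–O bond is made by oxidising acetylide 11 to ynolate 12, the O–Si bond by silylation to 13, and the carbon-bound silyl group is removed last. The silyl cap is used because the monolithium derivative of ethyne itself would not survive the warming the oxidation needs.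

## Roads not taken

**Alternative 1:** The cut is C4–C4a. Acid A2, activated as its mixed trifluoroacetic anhydride, would acylate either of the two equivalent ortho carbons of its symmetric aryl ether ring and close ring C to give A1.
- Merits: symmetry removes the regiochemical question, C2 is in place before the ring closes, no chromone has to be built and no metal catalyst is needed. From a ring A phenol the target is about four steps away, against nine from 17 here, and in that respect this road is better.
- Weak points: the symmetric phenol needs the tertiary allyl group between two oxygens, with a free hydroxyl para to it and the flanking ones protected; this hard part is left unsolved. The acylation medium is strongly acidic, which threatens the acetals, the alkene, and above all the C2–O bond, a benzylic aryl ether that can ionise (loss of configuration) or eliminate to a cinnamic acid. The acetate on ring B only damps this.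
- Comparison: against the shorter end game the chosen plan offers a ring A whose quaternary carbon is never forced onto an arene, and a stereocentre made last that meets nothing harsher than methanolic HCl.

**Alternative 2:** The cuts are C3–C4 and O1–C2. Salicylaldehyde A4, an orthoformate and a chiral phosphoric acid would form a 4-methoxy ortho-quinone methide (oxocarbenium ion) that takes up styrene A5 in a [4+2] reaction. This gives chromane A3 as both C4 epimers, which converge once C4 is oxidised to the ketone.
- Merits: the most convergent road; two bonds, ring C and C2 in one step; ring B is a commercial, unprotected styrene; the C4 mixture is harmless.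
- Weak points: the addition is stepwise through a para-hydroxybenzyl cation, so the configuration at C2 is decided in the collapse of a long-lived cation, where control by the chiral counter-anion is doubtful. C4 must then be taken from a benzylic methyl ether to a ketone beside a free phenol, and two allyl ethers removed. A4 is an analogue of 18, so this road replaces only the end game and still needs a ring A synthesis.
- Comparison: on paper it is shorter (about four steps from A4 against seven from 18). The chosen plan sets against this a stereo-defining step of a reaction class already proven on chromones.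

**Alternative 3:** The cuts are C4a–C4, C3–C4 and O1–C2. Iodophenol A7, carbon monoxide A9 and alkyne A8 would combine under PdCl2(PPh3)2 and a secondary amine (carbonylative Sonogashira coupling, then 6-endo closure) to give flavone A6.
- Merits: three components and ring C in one step with ring B attached. The phenol behind A7 is symmetric, so iodination poses no regiochemical question. The flavone is two steps from a ring A phenol, against six to chromone 24 here, which is better.
- Weak points: iodination of an electron-rich ring that carries a nucleophilic alkene. Oxidative addition into a doubly ortho-substituted, electron-rich C–I bond is slow, so direct coupling and five-membered closure compete. A6 still lacks the stereocentre, and enantioselective conjugate reduction of a 2-aryl-5,7-dioxygenated chromone is less secure than aryl addition to a 2-unsubstituted one. The symmetric phenol poses the same tertiary-allyl problem as in alternative 1.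
- Comparison: the chosen plan accepts a longer approach to the pyranone in exchange for an unambiguous ring A and a better precedented asymmetric step. The flavone is kept as a reserve for step 15.

Key step: step 6

Assumption: acid 6 is taken as a catalogue compound (it is the saponification product of its bulk methyl ester).
Assumption: the (S)-bisphosphine (S)-MeO-F12-BIPHEP, (S)-(6,6'-dimethoxybiphenyl-2,2'-diyl)bis[bis(3,4,5-trifluorophenyl)phosphane], is taken to give 2S, since (S)-biaryl bisphosphines give (S)-3-arylcyclohexanones and the chromone maps onto cyclohexenone with O1 in place of C4; if the sense proves opposite, the (R)-ligand is used.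

Step 1
Reactants: 1 2-(trimethylsilyl)ethanol; 2 trichloroethylene
Product: 5 [2-(ethynyloxy)ethyl]trimethylsilane, via dichlorovinyl ether 3 (not isolated), via lithium alkoxyacetylide 4 (not isolated)
Conditions: KH, THF, 0 °C; 2, −50 °C → rt; n-BuLi (2.5 equiv), −78 → −40 °C; aq NH4Cl
Reagents that add atoms: none
Why: Alkoxide/trichloroethylene route to ynol ethers: the potassium alkoxide of 1 adds to dichloroethyne formed in situ to give 3, and n-BuLi then effects elimination and chlorine–lithium exchange to acetylide 4, which is protonated on quench. The alkoxide is used at once and cold so that Peterson-type loss of ethene from the β-silyl alkoxide does not compete.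

Step 2
Reactants: 6 3,3-dimethylpent-4-enoic acid
Product: 7 3,3-dimethylpent-4-enoyl chloride
Conditions: (COCl)2, DMF (cat.), CH2Cl2, 0 °C → rt
Reagents that add atoms: oxalyl chloride, ClC(=O)C(=O)Cl
Why: Acid chloride formation through the Vilsmeier chloroiminium ion; the isolated vinyl group is untouched and the volatile by-products leave 7 ready for use.

Step 3
Reactants: 7 3,3-dimethylpent-4-enoyl chloride; 5 [2-(ethynyloxy)ethyl]trimethylsilane
Product: 9 4-(2-methylbut-3-en-2-yl)-3-[2-(trimethylsilyl)ethoxy]cyclobut-2-en-1-one (racemic), via ketene 8 (not isolated)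
Conditions: Et3N, CH2Cl2, rt → 40 °C (7 added slowly)
Reagents that add atoms: none
Why: Dehydrochlorination gives the tert-alkylketene 8, which like tert-butylketene is slow to dimerise and is trapped by the nucleophilic ynol ether 5 in a ketene–alkyne [2+2] cycloaddition; bonding of the alkyne CH carbon to the ketene carbonyl carbon fixes the 3-alkoxy-4-alkyl pattern. The C4 stereocentre is formed racemic and disappears in step 6.

Step 4
Reactants: 10 ethynyltrimethylsilane
Product: 13 triisopropyl{[(trimethylsilyl)ethynyl]oxy}silane, via lithium acetylide 11 (not isolated), via lithium ynolate 12 (not isolated)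
Conditions: n-BuLi, THF, −78 °C; t-BuOOLi (from t-BuOOH, LiN(SiMe3)2), −78 → 0 °C; i-Pr3SiOTf, −78 → 0 °C
Reagents that add atoms: tert-butyl hydroperoxide, CC(C)(C)OO; triisopropylsilyl trifluoromethanesulfonate, CC(C)[Si](OS(=O)(=O)C(F)(F)F)(C(C)C)C(C)C
Why: Oxidation of an alkynyllithium with lithium tert-butyl peroxide (the acetylide attacks the peroxide oxygen) gives ynolate 12, and the bulky silyl triflate is expected to react at oxygen to give a thermally stable siloxyalkyne. The trimethylsilyl group stands in for the hydrogen of ethyne, whose monolithium derivative would disproportionate on warming.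

Step 5
Reactants: 13 triisopropyl{[(trimethylsilyl)ethynyl]oxy}silane
Product: 14 (triisopropylsilyloxy)ethyne
Conditions: K2CO3 (cat.), MeOH, 0 °C
Reagents that add atoms: none
Why: Base-catalysed methanolysis of the alkynyl C–Si bond (protodesilylation); the hindered O–Si(i-Pr)3 bond and the electron-rich triple bond, which adds methanol only under acid catalysis, should survive the short cold exposure.

Step 6
Reactants: 9 4-(2-methylbut-3-en-2-yl)-3-[2-(trimethylsilyl)ethoxy]cyclobut-2-en-1-one; 14 (triisopropylsilyloxy)ethyne
Product: 17 2-(2-methylbut-3-en-2-yl)-5-(triisopropylsilyloxy)-3-[2-(trimethylsilyl)ethoxy]phenol, via vinylketene 15 (not isolated), via vinylcyclobutenone 16 (not isolated)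
Conditions: toluene, 80 °C then 110 °C (14 in excess)
Reagents that add atoms: none
Why: Danheiser benzannulation: thermal conrotatory four-electron opening of 9, with the tertiary group turning outward, gives vinylketene 15. Its ketene C=C bond adds to 14 in a polar [2+2] cycloaddition, the CH terminus of the siloxyalkyne bonding to the ketene carbonyl carbon (C4a–C5) and the oxygen-bearing carbon to the ketene α-carbon (C8–C8a), to give vinylcyclobutenone 16. 16 opens to a dienylketene, and ring A is closed by a thermally allowed disrotatory six-electron electrocyclisation that forms C5–C6; the resulting cyclohexa-2,4-dienone tautomerises to phenol 17. The closest known reaction type is the cyclobutenone–siloxyalkyne benzannulation to resorcinol monosilyl ethers, to which the 3-alkoxy group only adds the third oxygen. No stereocentre is formed, and the racemic C4 of 9 becomes the aromatic C6. The step needs the right regiochemistry in the [2+2] event, which the donor oxygen of 14 secures by polarising the triple bond, placing the silyloxy group meta and the tertiary group ortho to the new hydroxyl. It also needs chemoselectivity over the isolated vinyl group, which is far less nucleophilic than the ynol ether, and tautomerisation faster than sigmatropic migration of the allyl group; a Cope shift would end on the silyloxy-bearing carbon and cannot aromatise, so only a retro-Claisen shift remains as an escape.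

Step 7
Reactants: 17 2-(2-methylbut-3-en-2-yl)-5-(triisopropylsilyloxy)-3-[2-(trimethylsilyl)ethoxy]phenol
Product: 18 2-hydroxy-3-(2-methylbut-3-en-2-yl)-6-(triisopropylsilyloxy)-4-[2-(trimethylsilyl)ethoxy]benzaldehyde
Conditions: MgCl2, Et3N, (CH2O)n, MeCN, reflux; aq HCl
Reagents that add atoms: paraformaldehyde (as formaldehyde), C=O
Why: Casnati–Skattebøl ortho-formylation: the magnesium phenoxide of 17 delivers coordinated formaldehyde to an ortho carbon only, and with C6 occupied the sole ortho CH is C4a; a second formaldehyde oxidises the hydroxymethyl intermediate by hydride transfer. Silyl ether, alkyl ether and alkene are inert to MgCl2/Et3N.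

Step 8
Reactants: 18 2-hydroxy-3-(2-methylbut-3-en-2-yl)-6-(triisopropylsilyloxy)-4-[2-(trimethylsilyl)ethoxy]benzaldehyde
Product: 19 2-(methoxymethoxy)-3-(2-methylbut-3-en-2-yl)-6-(triisopropylsilyloxy)-4-[2-(trimethylsilyl)ethoxy]benzaldehyde
Conditions: NaH, MOMCl, THF/DMF, 0 °C → rt
Reagents that add atoms: chloromethyl methyl ether, COCCl
Why: O-Alkylation of the sodium phenoxide with the chloromethyl ether; NaH is used because the hydroxyl is chelated to the aldehyde and flanked by the tertiary group. With O5 capped, O8a is the only oxygen that can later close ring C.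

Step 9
Reactants: 19 2-(methoxymethoxy)-3-(2-methylbut-3-en-2-yl)-6-(triisopropylsilyloxy)-4-[2-(trimethylsilyl)ethoxy]benzaldehyde
Product: 20 1-{2-(methoxymethoxy)-3-(2-methylbut-3-en-2-yl)-6-(triisopropylsilyloxy)-4-[2-(trimethylsilyl)ethoxy]phenyl}prop-2-yn-1-ol (racemic)
Conditions: HC≡CMgBr, THF, −78 → −20 °C; aq NH4Cl
Reagents that add atoms: ethynylmagnesium bromide, C#C[Mg]Br
Why: 1,2-Addition of an alkynyl Grignard reagent to the aldehyde; the carbinol stereocentre is racemic and is destroyed in step 10. Magnesium as counter-ion and a cold quench are chosen so that the alkoxide does not take over the neighbouring silyl group.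

Step 10
Reactants: 20 1-{2-(methoxymethoxy)-3-(2-methylbut-3-en-2-yl)-6-(triisopropylsilyloxy)-4-[2-(trimethylsilyl)ethoxy]phenyl}prop-2-yn-1-ol
Product: 21 1-{2-(methoxymethoxy)-3-(2-methylbut-3-en-2-yl)-6-(triisopropylsilyloxy)-4-[2-(trimethylsilyl)ethoxy]phenyl}prop-2-yn-1-one
Conditions: MnO2 (activated), CH2Cl2, rt
Reagents that add atoms: none
Why: MnO2 oxidation of a benzylic and propargylic alcohol to the ynone; the reagent does not touch the isolated alkene, the acetal or the silyl groups.

Step 11
Reactants: 21 1-{2-(methoxymethoxy)-3-(2-methylbut-3-en-2-yl)-6-(triisopropylsilyloxy)-4-[2-(trimethylsilyl)ethoxy]phenyl}prop-2-yn-1-one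
Product: 23 7-hydroxy-5-(methoxymethoxy)-6-(2-methylbut-3-en-2-yl)-4H-chromen-4-one, via silylethyl chromone 22 (not isolated)
Conditions: CsF, DMF, 0 °C → rt, then 80 °C; aq NH4Cl
Reagents that add atoms: none
Why: Fluoride cleaves the aryl O–Si bond and the freed phenoxide adds 6-endo-dig to the ethynyl ketone, giving 22; anhydrous aprotic fluoride is the known way to obtain chromones, not five-membered products, from ortho-silyloxyaryl ethynyl ketones. On heating, fluoride attacks the trimethylsilyl group of the 7-ether, and fragmentation to ethene and the 7-oxidochromone, a vinylogous carboxylate leaving group, gives 23; only O8a can cyclise because O5 is an acetal.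

Step 12
Reactants: 23 7-hydroxy-5-(methoxymethoxy)-6-(2-methylbut-3-en-2-yl)-4H-chromen-4-one
Product: 24 5,7-bis(methoxymethoxy)-6-(2-methylbut-3-en-2-yl)-4H-chromen-4-one
Conditions: MOMCl, i-Pr2NEt, CH2Cl2, 0 °C → rt
Reagents that add atoms: chloromethyl methyl ether, COCCl
Why: Alkylation of the acidic, non-chelated 7-hydroxyl with the chloromethyl ether and a hindered amine; all remaining protecting groups are then acetals that one mild acid treatment removes.

Step 13
Reactants: 25 4-bromo-2-methoxyphenol
Product: 26 4-bromo-2-methoxy-1-(methoxymethoxy)benzene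
Conditions: MOMCl, i-Pr2NEt, CH2Cl2, 0 °C → rt
Reagents that add atoms: chloromethyl methyl ether, COCCl
Why: Standard methoxymethylation of a phenol; the acetal matches those on ring A.

Step 14
Reactants: 26 4-bromo-2-methoxy-1-(methoxymethoxy)benzene
Product: 28 [3-methoxy-4-(methoxymethoxy)phenyl]boronic acid, via aryllithium 27 (not isolated)
Conditions: n-BuLi, THF, −78 °C; B(Oi-Pr)3, −78 °C → rt; aq NH4Cl
Reagents that add atoms: triisopropyl borate, CC(C)OB(OC(C)C)OC(C)C; water, O
Why: Bromine–lithium exchange at −78 °C is faster than lithiation ortho to the acetal; aryllithium 27 is trapped as the borate and hydrolysed at near-neutral pH, which the acetal survives.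

Step 15
Reactants: 24 5,7-bis(methoxymethoxy)-6-(2-methylbut-3-en-2-yl)-4H-chromen-4-one; 28 [3-methoxy-4-(methoxymethoxy)phenyl]boronic acid
Product: 29 (2S)-5,7-bis(methoxymethoxy)-2-[3-methoxy-4-(methoxymethoxy)phenyl]-6-(2-methylbut-3-en-2-yl)-2,3-dihydro-4H-chromen-4-one
Conditions: [RhCl(C2H4)2]2 (cat.), (S)-MeO-F12-BIPHEP, KOH (aq, 0.2 equiv), toluene, 25 °C (28 in excess)
Reagents that add atoms: none
Why: Rhodium-catalysed asymmetric 1,4-addition of an arylboronic acid to a chromone (Hayashi–Miyaura reaction): transmetalation gives an aryl–rhodium species that inserts the C2=C3 bond, and the oxa-π-allyl enolate is protonated by water. The C2 stereocentre is set by the chiral bisphosphine, which exposes one enantiotopic face of C2 (catalyst control). The electron-poor ligand allows room temperature and little base, so the enolate should not open the ring, and the hindered vinyl group should not insert.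

Step 16
Reactants: 29 (2S)-5,7-bis(methoxymethoxy)-2-[3-methoxy-4-(methoxymethoxy)phenyl]-6-(2-methylbut-3-en-2-yl)-2,3-dihydro-4H-chromen-4-one
Product: 30 (2S)-5,7-dihydroxy-2-(4-hydroxy-3-methoxyphenyl)-6-(2-methylbut-3-en-2-yl)-2,3-dihydro-4H-chromen-4-one
Conditions: HCl, MeOH, 0 °C → rt
Reagents that add atoms: none
Why: Acid-catalysed transacetalisation with methanol removes the three methoxymethyl groups. A flavanone is configurationally stable in dilute acid and the monosubstituted alkene is not protonated under these conditions, so C2 stays S and the 1,1-dimethylallyl group stays intact.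

**Compound list**

1 | 2-(trimethylsilyl)ethanol | C[Si](C)(C)CCO | starting material
2 | trichloroethylene (1,1,2-trichloroethene) | ClC=C(Cl)Cl | starting material
3 | [2-(1,2-dichloroethenyloxy)ethyl]trimethylsilane (geometry not assigned; not isolated) | C[Si](C)(C)CCOC(Cl)=CCl | intermediate
4 | lithium [2-(trimethylsilyl)ethoxy]ethynide (not isolated) | [Li]C#COCC[Si](C)(C)C | intermediate
5 | [2-(ethynyloxy)ethyl]trimethylsilane | C#COCC[Si](C)(C)C | intermediate
6 | 3,3-dimethylpent-4-enoic acid | C=CC(C)(C)CC(=O)O | starting material
7 | 3,3-dimethylpent-4-enoyl chloride | C=CC(C)(C)CC(=O)Cl | intermediate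
8 | 3,3-dimethylpenta-1,4-dien-1-one, the (2-methylbut-3-en-2-yl)ketene (not isolated) | C=CC(C)(C)C=C=O | intermediate
9 | 4-(2-methylbut-3-en-2-yl)-3-[2-(trimethylsilyl)ethoxy]cyclobut-2-en-1-one (racemic) | C=CC(C)(C)C1C(=O)C=C1OCC[Si](C)(C)C | intermediate
10 | ethynyltrimethylsilane | C#C[Si](C)(C)C | starting material
11 | lithium (trimethylsilyl)ethynide (not isolated) | [Li]C#C[Si](C)(C)C | intermediate
12 | lithium 2-(trimethylsilyl)ethynolate (not isolated) | [Li]OC#C[Si](C)(C)C | intermediate
13 | triisopropyl{[(trimethylsilyl)ethynyl]oxy}silane | CC(C)[Si](OC#C[Si](C)(C)C)(C(C)C)C(C)C | intermediate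
14 | (triisopropylsilyloxy)ethyne | C#CO[Si](C(C)C)(C(C)C)C(C)C | intermediate
15 | 5,5-dimethyl-3-[2-(trimethylsilyl)ethoxy]hepta-1,3,6-trien-1-one (geometry not assigned; not isolated) | O=C=CC(OCC[Si](C)(C)C)=CC(C)(C)C=C | intermediate
16 | 4-{3,3-dimethyl-1-[2-(trimethylsilyl)ethoxy]penta-1,4-dien-1-yl}-3-(triisopropylsilyloxy)cyclobut-2-en-1-one (not isolated) | O=C1C=C(O[Si](C(C)C)(C(C)C)C(C)C)C1C(OCC[Si](C)(C)C)=CC(C)(C)C=C | intermediate
17 | 2-(2-methylbut-3-en-2-yl)-5-(triisopropylsilyloxy)-3-[2-(trimethylsilyl)ethoxy]phenol | C=CC(C)(C)c1c(O)cc(O[Si](C(C)C)(C(C)C)C(C)C)cc1OCC[Si](C)(C)C | intermediate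
18 | 2-hydroxy-3-(2-methylbut-3-en-2-yl)-6-(triisopropylsilyloxy)-4-[2-(trimethylsilyl)ethoxy]benzaldehyde | C=CC(C)(C)c1c(O)c(C=O)c(O[Si](C(C)C)(C(C)C)C(C)C)cc1OCC[Si](C)(C)C | intermediate
19 | 2-(methoxymethoxy)-3-(2-methylbut-3-en-2-yl)-6-(triisopropylsilyloxy)-4-[2-(trimethylsilyl)ethoxy]benzaldehyde | C=CC(C)(C)c1c(OCOC)c(C=O)c(O[Si](C(C)C)(C(C)C)C(C)C)cc1OCC[Si](C)(C)C | intermediate
20 | 1-{2-(methoxymethoxy)-3-(2-methylbut-3-en-2-yl)-6-(triisopropylsilyloxy)-4-[2-(trimethylsilyl)ethoxy]phenyl}prop-2-yn-1-ol (racemic) | C=CC(C)(C)c1c(OCOC)c(C(O)C#C)c(O[Si](C(C)C)(C(C)C)C(C)C)cc1OCC[Si](C)(C)C | intermediate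
21 | 1-{2-(methoxymethoxy)-3-(2-methylbut-3-en-2-yl)-6-(triisopropylsilyloxy)-4-[2-(trimethylsilyl)ethoxy]phenyl}prop-2-yn-1-one | C=CC(C)(C)c1c(OCOC)c(C(=O)C#C)c(O[Si](C(C)C)(C(C)C)C(C)C)cc1OCC[Si](C)(C)C | intermediate
22 | 5-(methoxymethoxy)-6-(2-methylbut-3-en-2-yl)-7-[2-(trimethylsilyl)ethoxy]-4H-chromen-4-one (not isolated) | C=CC(C)(C)c1c(OCC[Si](C)(C)C)cc2OC=CC(=O)c2c1OCOC | intermediate
23 | 7-hydroxy-5-(methoxymethoxy)-6-(2-methylbut-3-en-2-yl)-4H-chromen-4-one | C=CC(C)(C)c1c(O)cc2OC=CC(=O)c2c1OCOC | intermediate
24 | 5,7-bis(methoxymethoxy)-6-(2-methylbut-3-en-2-yl)-4H-chromen-4-one | C=CC(C)(C)c1c(OCOC)cc2OC=CC(=O)c2c1OCOC | intermediate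
25 | 4-bromo-2-methoxyphenol | COc1cc(Br)ccc1O | starting material
26 | 4-bromo-2-methoxy-1-(methoxymethoxy)benzene | COCOc1ccc(Br)cc1OC | intermediate
27 | [3-methoxy-4-(methoxymethoxy)phenyl]lithium (not isolated) | [Li]c1ccc(OCOC)c(OC)c1 | intermediate
28 | [3-methoxy-4-(methoxymethoxy)phenyl]boronic acid | COCOc1ccc(B(O)O)cc1OC | intermediate
29 | (2S)-5,7-bis(methoxymethoxy)-2-[3-methoxy-4-(methoxymethoxy)phenyl]-6-(2-methylbut-3-en-2-yl)-2,3-dihydro-4H-chromen-4-one | C=CC(C)(C)c1c(OCOC)cc2c(c1OCOC)C(=O)C[C@@H](c1ccc(OCOC)c(OC)c1)O2 | intermediate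
30 | (2S)-5,7-dihydroxy-2-(4-hydroxy-3-methoxyphenyl)-6-(2-methylbut-3-en-2-yl)-2,3-dihydro-4H-chromen-4-one | C=CC(C)(C)c1c(O)cc2c(c1O)C(=O)C[C@@H](c1ccc(O)c(OC)c1)O2 | target

**Step count and risks**

Total step count: 16. Longest linear sequence: 11 steps (1, 3, 6, 7, 8, 9, 10, 11, 12, 15, 16).

**Step 6 (key step).** The cyclohexa-2,4-dienone formed on ring closure may pass its allyl group to oxygen by a retro-Claisen shift before it enolises, because its sp3 carbon is crowded. Closure beside the quaternary carbon may also be slow enough for the vinylketene to dimerise or to acylate the product phenol.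
Fallback (sets out from 1, returns at 23): the tertiary allyl group is put onto a preformed phloroglucinol aldehyde by aromatic Claisen rearrangement instead of being built into the ring. Mitsunobu etherification (PPh3, diisopropyl azodicarboxylate, THF) of commercial 2,4,6-trihydroxybenzaldehyde with two equivalents of 1 should leave only the chelated hydroxyl free and give 2-hydroxy-4,6-bis[2-(trimethylsilyl)ethoxy]benzaldehyde F1. Alkylation with 1-bromo-3-methylbut-2-ene (K2CO3, DMF) gives 2-[(3-methylbut-2-en-1-yl)oxy]-4,6-bis[2-(trimethylsilyl)ethoxy]benzaldehyde F2. Heating (N,N-diethylaniline, 180 °C) moves the allyl group with inversion to the only free ortho carbon and gives 2-hydroxy-3-(2-methylbut-3-en-2-yl)-4,6-bis[2-(trimethylsilyl)ethoxy]benzaldehyde F3; a following Cope shift to the free para carbon is the weak point of this reserve. Protection as in step 8 gives 2-(methoxymethoxy)-3-(2-methylbut-3-en-2-yl)-4,6-bis[2-(trimethylsilyl)ethoxy]benzaldehyde F4. Ethynyl addition as in step 9 gives 1-{2-(methoxymethoxy)-3-(2-methylbut-3-en-2-yl)-4,6-bis[2-(trimethylsilyl)ethoxy]phenyl}prop-2-yn-1-ol F5, and MnO2 gives 1-{2-(methoxymethoxy)-3-(2-methylbut-3-en-2-yl)-4,6-bis[2-(trimethylsilyl)ethoxy]phenyl}prop-2-yn-1-one F6. CsF in DMF at 80 °C then removes both silylethyl groups, the phenoxide ortho to the ketone closes the pyranone, and 23 is reached.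

**Step 4.** The ambident ynolate 12 may be silylated at carbon, since the silyl substituent stabilises its ketene-like carbanion form; this would give a bis-silylketene instead of 13. Oxygen transfer to 11 may also be incomplete.
Fallback (sets out from 9 and 5, returns at 23): the siloxyalkyne is given up and ynol ether 5, already in hand, serves as the two-carbon partner in the same benzannulation. Heating 9 with 5 in toluene at 80 °C should give 2-(2-methylbut-3-en-2-yl)-3,5-bis[2-(trimethylsilyl)ethoxy]phenol F7. Its formylation under the conditions of step 7 can again only reach the one free ortho carbon and gives aldehyde F3 of the preceding fallback; F4, F5 and F6 then lead to 23 as described there. O7 and O8a no longer differ, which is harmless because only O8a stands ortho to the ketone.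

**Step 7.** Hydroxymethylation at C4a may be slow because the neighbouring triisopropylsilyloxy group screens that carbon, and prolonged heating would favour diarylmethane condensation.
Fallback (sets out from 9, returns at 18): the formyl carbon is brought in with the alkyne. Oxidation of the lithium acetylide of commercial 3,3-diethoxyprop-1-yne with lithium tert-butyl peroxide and O-silylation as in step 4 gives [(3,3-diethoxyprop-1-yn-1-yl)oxy]triisopropylsilane F8. Benzannulation with 9 as in step 6 places the acetal carbon between the new hydroxyl and the silyl ether and gives 2-(diethoxymethyl)-6-(2-methylbut-3-en-2-yl)-3-(triisopropylsilyloxy)-5-[2-(trimethylsilyl)ethoxy]phenol F9. Mild hydrolysis (pyridinium p-toluenesulfonate, wet acetone) gives 18.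

**Step 11.** The phenoxide may close 5-exo-dig to a five-membered ketone, or the terminal ynone may oligomerise under basic fluoride before it cyclises.
Fallback (sets out from 21, returns at 22): the alkyne is first turned into an enaminone, for which only six-membered closure is possible. Conjugate addition of diethylamine (THF, rt) gives (2E)-3-(diethylamino)-1-{2-(methoxymethoxy)-3-(2-methylbut-3-en-2-yl)-6-(triisopropylsilyloxy)-4-[2-(trimethylsilyl)ethoxy]phenyl}prop-2-en-1-one F10. Bu4NF buffered with acetic acid (THF, rt then 50 °C) removes the silyl group, and the phenol displaces the amine by addition–elimination to give 22. CsF in DMF at 80 °C converts 22 into 23 as in the second half of step 11.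

**Step 15.** Turnover may be poor on the electron-rich, 5,7-dioxygenated chromone, so that protodeboronation of 28 wins. The rhodium enolate or the product may also open to the chalcone and erode the enantiomeric purity.
Fallback (sets out from 26, 10 and 19, returns at 29): ring B is attached before ring C is closed, and C2 is set by hydride instead of aryl transfer. Sonogashira coupling of 26 with 10 (PdCl2(PPh3)2, CuI, Et3N, 60 °C) gives {[3-methoxy-4-(methoxymethoxy)phenyl]ethynyl}trimethylsilane F11, and K2CO3 in methanol gives 4-ethynyl-2-methoxy-1-(methoxymethoxy)benzene F12. Its lithium acetylide adds to 19 to give 1-{2-(methoxymethoxy)-3-(2-methylbut-3-en-2-yl)-6-(triisopropylsilyloxy)-4-[2-(trimethylsilyl)ethoxy]phenyl}-3-[3-methoxy-4-(methoxymethoxy)phenyl]prop-2-yn-1-ol F13. MnO2 gives 1-{2-(methoxymethoxy)-3-(2-methylbut-3-en-2-yl)-6-(triisopropylsilyloxy)-4-[2-(trimethylsilyl)ethoxy]phenyl}-3-[3-methoxy-4-(methoxymethoxy)phenyl]prop-2-yn-1-one F14. CsF in DMF (rt, then 80 °C) gives 7-hydroxy-5-(methoxymethoxy)-2-[3-methoxy-4-(methoxymethoxy)phenyl]-6-(2-methylbut-3-en-2-yl)-4H-chromen-4-one F15. Methoxymethylation as in step 12 gives 5,7-bis(methoxymethoxy)-2-[3-methoxy-4-(methoxymethoxy)phenyl]-6-(2-methylbut-3-en-2-yl)-4H-chromen-4-one F16, the same compound as A6. Copper hydride conjugate reduction (Cu(OAc)2, DTBM-SEGPHOS in the enantiomeric form that gives 2S, diethoxymethylsilane, tert-butanol, toluene) then gives 29.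

## Further compounds

F1 | step 6 | 2-hydroxy-4,6-bis[2-(trimethylsilyl)ethoxy]benzaldehyde | O=Cc1c(O)cc(OCC[Si](C)(C)C)cc1OCC[Si](C)(C)C
F2 | step 6 | 2-[(3-methylbut-2-en-1-yl)oxy]-4,6-bis[2-(trimethylsilyl)ethoxy]benzaldehyde | CC(C)=CCOc1cc(OCC[Si](C)(C)C)cc(OCC[Si](C)(C)C)c1C=O
F3 | step 6 | 2-hydroxy-3-(2-methylbut-3-en-2-yl)-4,6-bis[2-(trimethylsilyl)ethoxy]benzaldehyde | C=CC(C)(C)c1c(O)c(C=O)c(OCC[Si](C)(C)C)cc1OCC[Si](C)(C)C
F4 | step 6 | 2-(methoxymethoxy)-3-(2-methylbut-3-en-2-yl)-4,6-bis[2-(trimethylsilyl)ethoxy]benzaldehyde | C=CC(C)(C)c1c(OCOC)c(C=O)c(OCC[Si](C)(C)C)cc1OCC[Si](C)(C)C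
F5 | step 6 | 1-{2-(methoxymethoxy)-3-(2-methylbut-3-en-2-yl)-4,6-bis[2-(trimethylsilyl)ethoxy]phenyl}prop-2-yn-1-ol (racemic) | C=CC(C)(C)c1c(OCOC)c(C(O)C#C)c(OCC[Si](C)(C)C)cc1OCC[Si](C)(C)C
F6 | step 6 | 1-{2-(methoxymethoxy)-3-(2-methylbut-3-en-2-yl)-4,6-bis[2-(trimethylsilyl)ethoxy]phenyl}prop-2-yn-1-one | C=CC(C)(C)c1c(OCOC)c(C(=O)C#C)c(OCC[Si](C)(C)C)cc1OCC[Si](C)(C)C
F7 | step 4 | 2-(2-methylbut-3-en-2-yl)-3,5-bis[2-(trimethylsilyl)ethoxy]phenol | C=CC(C)(C)c1c(O)cc(OCC[Si](C)(C)C)cc1OCC[Si](C)(C)C
F8 | step 7 | [(3,3-diethoxyprop-1-yn-1-yl)oxy]triisopropylsilane | CCOC(OCC)C#CO[Si](C(C)C)(C(C)C)C(C)C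
F9 | step 7 | 2-(diethoxymethyl)-6-(2-methylbut-3-en-2-yl)-3-(triisopropylsilyloxy)-5-[2-(trimethylsilyl)ethoxy]phenol | C=CC(C)(C)c1c(O)c(C(OCC)OCC)c(O[Si](C(C)C)(C(C)C)C(C)C)cc1OCC[Si](C)(C)C
F10 | step 11 | (2E)-3-(diethylamino)-1-{2-(methoxymethoxy)-3-(2-methylbut-3-en-2-yl)-6-(triisopropylsilyloxy)-4-[2-(trimethylsilyl)ethoxy]phenyl}prop-2-en-1-one | C=CC(C)(C)c1c(OCOC)c(C(=O)/C=C/N(CC)CC)c(O[Si](C(C)C)(C(C)C)C(C)C)cc1OCC[Si](C)(C)C
F11 | step 15 | {[3-methoxy-4-(methoxymethoxy)phenyl]ethynyl}trimethylsilane | COCOc1ccc(C#C[Si](C)(C)C)cc1OC
F12 | step 15 | 4-ethynyl-2-methoxy-1-(methoxymethoxy)benzene | COCOc1ccc(C#C)cc1OC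
F13 | step 15 | 1-{2-(methoxymethoxy)-3-(2-methylbut-3-en-2-yl)-6-(triisopropylsilyloxy)-4-[2-(trimethylsilyl)ethoxy]phenyl}-3-[3-methoxy-4-(methoxymethoxy)phenyl]prop-2-yn-1-ol (racemic) | C=CC(C)(C)c1c(OCOC)c(C(O)C#Cc2ccc(OCOC)c(OC)c2)c(O[Si](C(C)C)(C(C)C)C(C)C)cc1OCC[Si](C)(C)C
F14 | step 15 | 1-{2-(methoxymethoxy)-3-(2-methylbut-3-en-2-yl)-6-(triisopropylsilyloxy)-4-[2-(trimethylsilyl)ethoxy]phenyl}-3-[3-methoxy-4-(methoxymethoxy)phenyl]prop-2-yn-1-one | C=CC(C)(C)c1c(OCOC)c(C(=O)C#Cc2ccc(OCOC)c(OC)c2)c(O[Si](C(C)C)(C(C)C)C(C)C)cc1OCC[Si](C)(C)C
F15 | step 15 | 7-hydroxy-5-(methoxymethoxy)-2-[3-methoxy-4-(methoxymethoxy)phenyl]-6-(2-methylbut-3-en-2-yl)-4H-chromen-4-one | C=CC(C)(C)c1c(O)cc2OC(c3ccc(OCOC)c(OC)c3)=CC(=O)c2c1OCOC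
F16 | step 15 | 5,7-bis(methoxymethoxy)-2-[3-methoxy-4-(methoxymethoxy)phenyl]-6-(2-methylbut-3-en-2-yl)-4H-chromen-4-one | C=CC(C)(C)c1c(OCOC)cc2OC(c3ccc(OCOC)c(OC)c3)=CC(=O)c2c1OCOC
A1 | alternative 1 | (2S)-2-[4-(acetyloxy)-3-methoxyphenyl]-5,7-bis(methoxymethoxy)-6-(2-methylbut-3-en-2-yl)-2,3-dihydro-4H-chromen-4-one | C=CC(C)(C)c1c(OCOC)cc2c(c1OCOC)C(=O)C[C@@H](c1ccc(OC(C)=O)c(OC)c1)O2
A2 | alternative 1 | (3S)-3-[4-(acetyloxy)-3-methoxyphenyl]-3-[3,5-bis(methoxymethoxy)-4-(2-methylbut-3-en-2-yl)phenoxy]propanoic acid | C=CC(C)(C)c1c(OCOC)cc(O[C@@H](CC(=O)O)c2ccc(OC(C)=O)c(OC)c2)cc1OCOC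
A3 | alternative 2 | (2S)-5,7-bis(allyloxy)-2-(4-hydroxy-3-methoxyphenyl)-4-methoxy-6-(2-methylbut-3-en-2-yl)chromane (both C4 epimers) | C=CC(C)(C)c1c(OCC=C)cc2c(c1OCC=C)C(OC)C[C@@H](c1ccc(O)c(OC)c1)O2
A4 | alternative 2 | 2,4-bis(allyloxy)-6-hydroxy-3-(2-methylbut-3-en-2-yl)benzaldehyde | C=CC(C)(C)c1c(OCC=C)cc(O)c(C=O)c1OCC=C
A5 | alternative 2 | 2-methoxy-4-vinylphenol | C=Cc1ccc(O)c(OC)c1
A6 | alternative 3 | 5,7-bis(methoxymethoxy)-2-[3-methoxy-4-(methoxymethoxy)phenyl]-6-(2-methylbut-3-en-2-yl)-4H-chromen-4-one | C=CC(C)(C)c1c(OCOC)cc2c(c1OCOC)C(=O)C=C(c1ccc(OCOC)c(OC)c1)O2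
A7 | alternative 3 | 2-iodo-3,5-bis(methoxymethoxy)-4-(2-methylbut-3-en-2-yl)phenol | C=CC(C)(C)c1c(OCOC)cc(O)c(I)c1OCOC
A8 | alternative 3 | 4-ethynyl-2-methoxy-1-(methoxymethoxy)benzene | C#Cc1ccc(OCOC)c(OC)c1
A9 | alternative 3 | carbon monoxide | [C-]#[O+]
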